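## Analysis of the target

The target 20 is a bisabolane-type triester, numbered here as ring C1–C6 with angelate oxygens on C1 and C2, a methyl group on C3, an epoxide across C3/C4, a methylene at C5 and, on C6, the chain C7(=C14H2)–C8(OAng)–C9H2–C10–C11(CH3)2, whose C10/C11 bond carries a second epoxide. Read from the SMILES, the seven stereocentres are 1R,2S,3S,4S,6R,8S,10R. On the ring the C1 oxygen and the epoxide oxygen lie on one face (called the upper face below), while the C2 oxygen, the C3 methyl and the C6 chain lie on the other, so the substituents on C6, C1 and C2 are trans, trans and can all be equatorial. C8 is insulated from the ring by the sp2 carbon C7 and C10 lies two atoms further out, so C8 is best bought and C10 set by a reagent. The three (Z)-2-methylbut-2-enoates isomerise to the E esters under nucleophilic catalysis, strong base or prolonged heating, the 2,2-dimethyloxirane is acid-labile and the C8 ester is allylic. Late intermediates carry several C=C bonds of different kinds (a methylidene, a trisubstituted chain alkene, the enoates and at some stages a ring alkene), so every oxidation has to choose both an alkene and a face, and this is the main difficulty. The plan rests on one feature: the oxygens on C1 and C4 sit 1,4 across the ring on the same face and the C6 substituent is trans to the C1 oxygen, which is the arrangement of the oxygen bridge and an endo substituent in a 7-oxabicyclo[2.2.1]heptene, the cycloadduct of 3-methylfuran 6 (C1–C4, the methyl group and the oxygen) with a vinyl ketone (C5, C6, C7).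

## Retrosynthetic reasoning

**20 to 19.** The two C–O bonds of the C10/C11 epoxide are cut last. This is the most acid-labile group and is too far from any stereocentre to be relayed, so it needs reagent control. In 19 the ring alkene is already oxidised, so the forward step only has to prefer an unhindered, electron-rich trisubstituted alkene over a hindered methylidene and three enoates.

**19 to 16 and 17.** The three acyl C–O bonds are cut together. The angelates are put on once, after every step that uses strong base, fluoride or hydride, because they isomerise and migrate. The forward reaction has to acylate three hindered secondary hydroxyls without a nucleophilic catalyst.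

**16 to 15 to 14.** The C2 carbinol goes back to a ketone, and the two hydroxyls at C1 and C8 to silyl ethers. The ketone is what the bridge opening delivers. The free C1 hydroxyl on the upper face is the handle for delivering hydride to that face, which puts the new C2 oxygen trans to it; this is why the silyl groups come off before the reduction.

**14 to 13.** The C3/C4 epoxide is cut back to the enone. Among all alkenes present only the enone is electrophilic, so a nucleophilic peroxide is chemoselective. The face is set by the equatorial C6 substituent, as in 5-substituted cyclohex-2-enones, and this is the upper face. Epoxidising at the ester stage instead would require an electrophilic oxidant to choose alkene and face at once.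

**13 to 12.** The C4–O bond is re-formed in the retrosynthetic sense: the silyloxy enone comes from an oxygen-bridged ketone by β-elimination. In 12 the C2 ketone can enolise only toward C3, because C1 is a bridgehead, so the forward elimination is regiochemically unambiguous. It creates C3=C4 in conjugation and releases the C1 oxygen with the configuration fixed in the cycloaddition.

**12 to 11 to 10 to 8.** These are functional-group changes on the bicycle: the C2 ketone comes from the exo C2 alcohol, the C7 methylidene from the C7 ketone, and the C2 oxygen from hydroboration of the strained C2=C3 alkene. The order is forced. A C7 ketone has the bridge oxygen β to it (at C1) and would open the bridge the wrong way under base, so it must become the methylidene before the C2 ketone meets base. Hydroboration comes first, while the strained alkene is the only reactive one, and it also ends the risk of cycloreversion.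

**8 to 7 to 5 and 6.** C1–C6 and C4–C5 are cut. This cycloaddition closes the carbocycle, sets C1, C4 and C6, places both ring oxygens on one face and brings in the complete chain. The C8 hydroxyl of 5 is left free for two-point binding to the catalyst and is silylated afterwards.

**5 to 4 to 3 to 1 and 2.** The C6–C7 bond is formed by vinylation of the Weinreb amide 4; the amide comes from the ester 3; the C9–C10 bond comes from opening the epoxide 1 at its methylene carbon with the alkenyl reagent 2. The stereocentre is bought in 1, and no bond to it is broken on the way to C8.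

## Alternatives that were turned down

Alternative 1: Disconnection of C1–C6 and C3=C4, leading to ethyl (1S,6R)-6-(benzyloxy)-4-methyl-5-oxocyclohex-3-ene-1-carboxylate A1.
- Forward key step: a diarylprolinol silyl ether catalyst turns ethyl (E)-4-oxobut-2-enoate A3 into its iminium ion. tert-Butyl 4-(benzyloxy)-2-methyl-3-oxobutanoate A2 adds through its benzyloxy-bearing carbon (C1–C6). Acid then closes C3=C4 by aldol condensation and removes the tert-butyl ester by decarboxylation.
- For: cheap achiral components and a catalytic asymmetric step. A1 already has the C2 ketone, the C3=C4 alkene and the C1 oxygen. The chosen route reaches that stage (13) only after hydroboration, two oxidation-level changes and the bridge opening, so this alternative is stronger on the ring by about four steps.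
- Against: the acidic and nucleophilic site of A2 is the carbon between its two carbonyls, not the benzyloxymethyl carbon, so the required Michael regiochemistry runs against the inherent reactivity. C1 of A1 is an α-alkoxy ketone centre exposed to acid during the condensation. C6 carries only an ester, so C7–C11 and the C8 stereocentre must be built afterwards through intermediates in which C6 is α to a carbonyl and can epimerise.
- Comparison: the chosen strategy gives up the direct access to the enone. In exchange it brings the finished C7–C11 chain with C8 into the ring-forming step and ties C1, C4 and C6 together in a concerted event.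

Alternative 2: The ring is closed late at C3=C4 by metathesis of an acyclic triene whose C1/C2 trans-diol is a chiral-pool acetonide.
- Forward key step: a copper-mediated conjugate allylation of (E)-1-[2,2-dimethyl-5-(prop-1-en-2-yl)-1,3-dioxolan-4-yl]-6-methylhepta-1,5-dien-3-one A5 forms C5–C6. The silyl enol ether is methylenated in the same pot through a Mannich addition, N-methylation and elimination, giving 4-[2,2-dimethyl-5-(prop-1-en-2-yl)-1,3-dioxolan-4-yl]-9-methyl-5-methylidenedeca-1,8-dien-6-one A4.
- For: both ring carbinols are bought with the correct trans relation. This is stronger than the chosen route at C2, where a reduction has to be steered. The one-pot step builds two bonds, and six-ring metathesis is dependable.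
- Against: C6 is set by acyclic 1,2-induction in an allyl transfer, which is the least selective kind of cuprate addition and prone to 1,2-attack. A4 is a reactive α-methylene ketone. In the metathesis the allyl group can pair with the chain alkene (seven-membered ring) or the enone alkene instead of the hindered isopropenyl group. C8 is a ketone that still needs a reagent-controlled 1,2-reduction of a cross-conjugated enone.
- Comparison: the chosen strategy sets C6 by cycloaddition geometry, has no metathesis competition and carries C8 at the right oxidation level from the first step.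

Alternative 3: Disconnection of C2–C3.
- Forward key step: (Z)-2-[(tert-butyldimethylsilyl)oxy]-3-{3-[(tert-butyldimethylsilyl)oxy]-6-methylhepta-1,5-dien-2-yl}-6-iodohept-5-enal A7 cyclises under Nozaki–Hiyama–Kishi conditions (CrCl2, divalent chromium, with catalytic NiCl2) to 6-[(tert-butyldimethylsilyl)oxy]-5-{3-[(tert-butyldimethylsilyl)oxy]-6-methylhepta-1,5-dien-2-yl}-2-methylcyclohex-2-en-1-ol A6.
- For: mild and chemoselective. The ring alkene and the C2 carbinol appear at their final oxidation level in the ring-closing step. After ring closure this is shorter than the chosen route, which needs a redox detour at C2.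
- Against: A7 contains C1, C6 and C8 plus a Z-trisubstituted iodoalkene, all of which must be assembled in a long linear sequence. Its α-silyloxy aldehyde can epimerise. The C2 configuration depends on a Felkin–chelate balance in the closure. In A6 the free allylic hydroxyl on the lower face would direct an epoxidation to the wrong face.
- Comparison: the chosen strategy reaches its precursor in three steps and creates three stereocentres from one. It pays for that with the functional-group work on the bicycle.

Key step: step 4

Remark 1: the numbering and the descriptors 1R,2S,3S,4S,6R,8S,10R are those derived from the SMILES of the target; intermediates are drawn so that each ring atom keeps the spatial arrangement of the target.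

Remark 2: the (S,S) ligand is taken as the one that leaves the Re face of C6 open in a square-planar chelate, and the D-fructose-derived ketone as the one that gives a 10R epoxide from a 2-methylalk-2-ene.

## Route

Step 1
Reactants: 1 methyl (2S)-oxirane-2-carboxylate; 2 (2-methylprop-1-en-1-yl)magnesium bromide
Product: 3 methyl (2S)-2-hydroxy-5-methylhex-4-enoate
Conditions: CuI (10 mol %), THF, −40 °C; aq. NH4Cl
Reagents that add atoms: none
Why: Copper-catalysed Grignard opening of a glycidic ester is an SN2 attack at the unsubstituted ring carbon, so no bond at the stereocentre is broken and the bought S centre becomes C8; the low temperature keeps the reagent away from the ester carbonyl.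

Step 2
Reactants: 3 methyl (2S)-2-hydroxy-5-methylhex-4-enoate
Product: 4 (2S)-2-hydroxy-N-methoxy-N,5-dimethylhex-4-enamide
Conditions: MeONHMe·HCl, i-PrMgCl, THF, −20 to 0 °C
Reagents that add atoms: N,O-dimethylhydroxylamine hydrochloride, CNOC.Cl
Why: Weinreb amide formation by aminolysis of the ester with the chloromagnesium amide; the α-hydroxyl is carried as its magnesium alkoxide, which disfavours α-deprotonation, so C8 should keep its configuration.

Step 3
Reactants: 4 (2S)-2-hydroxy-N-methoxy-N,5-dimethylhex-4-enamide
Product: 5 (4S)-4-hydroxy-7-methylocta-1,6-dien-3-one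
Conditions: CH2=CHMgBr (3.5 equiv), THF, −78 to 0 °C; inverse quench into cold 1 M HCl
Reagents that add atoms: vinylmagnesium bromide, C=C[Mg]Br
Why: Weinreb ketone synthesis: the chelated tetrahedral adduct survives until the quench, so addition stops at the ketone; quenching into cold acid protonates the released amine before it can add to the vinyl ketone.

Step 4
Reactants: 5 (4S)-4-hydroxy-7-methylocta-1,6-dien-3-one; 6 3-methylfuran
Product: 7 (2S)-2-hydroxy-5-methyl-1-[(1S,2S,4S)-5-methyl-7-oxabicyclo[2.2.1]hept-5-en-2-yl]hex-4-en-1-one (endo adduct)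
Conditions: 6 (5 equiv), [Cu((S,S)-t-Bu-box)](SbF6)2 (10 mol %, divalent copper; ligand 2,2'-(propane-2,2-diyl)bis[(4S)-4-tert-butyl-4,5-dihydrooxazole]), 4 Å molecular sieves, CH2Cl2, −78 °C
Reagents that add atoms: none
Why: The hydroxy enone 5 binds the copper centre through its carbonyl and hydroxyl oxygens in a five-membered s-cis chelate, which lowers the LUMO; 6 then adds in a concerted, asynchronous [4+2] cycloaddition in which the bond from the enone β-carbon (C5) to the furan carbon next to the methyl group (C4) runs ahead of the C6–C1 bond. The closest known reaction type is the copper bis(oxazoline)-catalysed Diels–Alder reaction of furan with two-point-binding acryloyl dienophiles and of α'-hydroxy enones with dienes. The carbocyclic six-membered ring is closed by this intermolecular [4+2] cycloaddition (bonds C1–C6 and C4–C5) as part of a 7-oxabicyclo[2.2.1]heptene whose bridge is the furan oxygen. Regioselectivity (methyl-bearing carbon para to C6) follows from the larger HOMO coefficient at the furan α-carbon adjacent to the methyl group, which pairs with the electrophilic β-carbon. C6 is set by the face of the dienophile: in the planar chelate the C9 chain on the 8S centre covers the Si face of C6 and the tert-butyl group of the (S,S) ligand covers the same face, so the diene should add to the Re face (matched pair). C1 and C4 are then fixed relative to C6 by suprafacial addition and the endo orientation (secondary overlap of the furan with the bound carbonyl), which places the acyl group trans to the bridge oxygen. The step needs regio-, endo- and face-selectivity under kinetic control; −78 °C and a non-coordinating counter-ion are chosen because the adduct can revert and the furan can instead undergo conjugate alkylation at higher temperature.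

Step 5
Reactants: 7 (2S)-2-hydroxy-5-methyl-1-[(1S,2S,4S)-5-methyl-7-oxabicyclo[2.2.1]hept-5-en-2-yl]hex-4-en-1-one
Product: 8 (2S)-5-methyl-1-[(1S,2S,4S)-5-methyl-7-oxabicyclo[2.2.1]hept-5-en-2-yl]-2-(triethylsilyloxy)hex-4-en-1-one
Conditions: Et3SiCl, imidazole, CH2Cl2, −20 to 0 °C
Reagents that add atoms: chlorotriethylsilane, CC[Si](Cl)(CC)CC
Why: Standard silylation of a secondary α-hydroxy ketone, run cold and without strong base because 7 can revert to its components or open at C1–O by enolisation toward C6; the silyl ether protects C8–OH from the later oxidation.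

Step 6
Reactants: 8 (2S)-5-methyl-1-[(1S,2S,4S)-5-methyl-7-oxabicyclo[2.2.1]hept-5-en-2-yl]-2-(triethylsilyloxy)hex-4-en-1-one
Product: 10 (2S)-1-[(1R,2S,4S,5S,6S)-6-hydroxy-5-methyl-7-oxabicyclo[2.2.1]heptan-2-yl]-5-methyl-2-(triethylsilyloxy)hex-4-en-1-one (exo hydroxyl; endo methyl), via exo C2 catecholboronate 9 (not isolated)
Conditions: catecholborane, RhCl(PPh3)3 (3 mol %), THF, 0 °C to rt; then 30% H2O2, pH 7 phosphate buffer, 0 °C
Reagents that add atoms: catecholborane, B1Oc2ccccc2O1 (its boron and catechol unit stay in 9 only); hydrogen peroxide, OO (oxygen on C2 of 10)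
Why: Rhodium-catalysed hydroboration with catecholborane takes a strained bicyclic alkene much faster than a ketone or the unstrained trisubstituted chain alkene; boron goes to the less substituted C2 and hydrogen to C3, both from the exo face, because the endo face is covered by the C6 acyl group. Buffered peroxide oxidation with retention gives the exo alcohol; the two new centres (C2, C3) are temporary, and cycloreversion is no longer possible after this step.

Step 7
Reactants: 10 (2S)-1-[(1R,2S,4S,5S,6S)-6-hydroxy-5-methyl-7-oxabicyclo[2.2.1]heptan-2-yl]-5-methyl-2-(triethylsilyloxy)hex-4-en-1-one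
Product: 11 (1R,2S,3S,4S,6R)-3-methyl-6-[(3S)-6-methyl-3-(triethylsilyloxy)hepta-1,5-dien-2-yl]-7-oxabicyclo[2.2.1]heptan-2-ol
Conditions: Cp2Ti(μ-CH2)(μ-Cl)AlMe2 (Tebbe reagent, 3 equiv), pyridine, THF/toluene, −40 to 0 °C; aq. NaOH work-up
Reagents that add atoms: Tebbe reagent, C[Al-]1(C)C[Ti]([Cl+]1)(C2C=CC=C2)C3C=CC=C3 (only its CH2 group stays in 11)
Why: Tebbe methylenation is a non-basic carbonyl olefination through a titanium methylidene, so the hindered, enolisable C7 ketone should be converted without epimerising C6 or C8 and without β-elimination of the C1–O bridge. The free hydroxyl consumes one equivalent of the reagent with loss of methane, is carried as a metal alkoxide and returns on work-up, which is why an excess is used. The step is placed after step 6 because the titanium carbene would attack the strained alkene of 8 and a C7 methylidene would compete in the hydroboration.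

Step 8
Reactants: 11 (1R,2S,3S,4S,6R)-3-methyl-6-[(3S)-6-methyl-3-(triethylsilyloxy)hepta-1,5-dien-2-yl]-7-oxabicyclo[2.2.1]heptan-2-ol
Product: 12 (1R,3R,4S,6R)-3-methyl-6-[(3S)-6-methyl-3-(triethylsilyloxy)hepta-1,5-dien-2-yl]-7-oxabicyclo[2.2.1]heptan-2-one
Conditions: Dess–Martin periodinane, NaHCO3, CH2Cl2, 0 °C to rt
Reagents that add atoms: none
Why: Dess–Martin oxidation of a secondary alcohol under buffered, non-basic conditions; the alkenes and the silyl ether are inert, and the β-alkoxy ketone is not exposed to base before the next step.

Step 9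
Reactants: 12 (1R,3R,4S,6R)-3-methyl-6-[(3S)-6-methyl-3-(triethylsilyloxy)hepta-1,5-dien-2-yl]-7-oxabicyclo[2.2.1]heptan-2-one
Product: 13 (5R,6R)-2-methyl-5-[(3S)-6-methyl-3-(triethylsilyloxy)hepta-1,5-dien-2-yl]-6-(triethylsilyloxy)cyclohex-2-en-1-one
Conditions: Et3SiOTf, Et3N, CH2Cl2, −40 to 0 °C
Reagents that add atoms: triethylsilyl trifluoromethanesulfonate, CC[Si](CC)(CC)OS(=O)(=O)C(F)(F)F
Why: Silyl triflate/amine-induced β-elimination of a 7-oxabicyclo[2.2.1]heptan-2-one (E1cB type): the ketone can enolise only toward C3 because C1 is a bridgehead (Bredt's rule), and the silylated bridge oxygen leaves C4 with release of ring strain. The oxygen stays on C1 with its configuration and is capped as the silyl ether in the same operation; C6 and C8 are untouched.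

Step 10
Reactants: 13 (5R,6R)-2-methyl-5-[(3S)-6-methyl-3-(triethylsilyloxy)hepta-1,5-dien-2-yl]-6-(triethylsilyloxy)cyclohex-2-en-1-one
Product: 14 (1S,3R,4R,6S)-1-methyl-4-[(3S)-6-methyl-3-(triethylsilyloxy)hepta-1,5-dien-2-yl]-3-(triethylsilyloxy)-7-oxabicyclo[4.1.0]heptan-2-one
Conditions: t-BuOOH, benzyltrimethylammonium hydroxide (cat.), THF, 0 °C
Reagents that add atoms: tert-butyl hydroperoxide, CC(C)(C)OO
Why: Weitz–Scheffer (nucleophilic) epoxidation touches only the enone among the alkenes present. As in 5-substituted cyclohex-2-enones of the carvone type, the peroxide should add axially to C4 on the face opposite the equatorial C6 substituent, and ring closure on that face places the epoxide oxygen on the upper face, cis to the C1 oxygen, which sets C3 and C4.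

Step 11
Reactants: 14 (1S,3R,4R,6S)-1-methyl-4-[(3S)-6-methyl-3-(triethylsilyloxy)hepta-1,5-dien-2-yl]-3-(triethylsilyloxy)-7-oxabicyclo[4.1.0]heptan-2-one
Product: 15 (1S,3R,4R,6S)-3-hydroxy-4-[(3S)-3-hydroxy-6-methylhepta-1,5-dien-2-yl]-1-methyl-7-oxabicyclo[4.1.0]heptan-2-one
Conditions: HF·pyridine, pyridine, THF, 0 °C to rt
Reagents that add atoms: none
Why: Buffered fluoride cleavage of both triethylsilyl ethers; the electron-poor α,β-epoxy ketone and the alkenes tolerate these conditions.

Step 12
Reactants: 15 (1S,3R,4R,6S)-3-hydroxy-4-[(3S)-3-hydroxy-6-methylhepta-1,5-dien-2-yl]-1-methyl-7-oxabicyclo[4.1.0]heptan-2-one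
Product: 16 (1R,2S,3R,4R,6S)-4-[(3S)-3-hydroxy-6-methylhepta-1,5-dien-2-yl]-1-methyl-7-oxabicyclo[4.1.0]heptane-2,3-diol
Conditions: Me4NBH(OAc)3, MeCN/AcOH, −30 °C
Reagents that add atoms: none
Why: Hydroxyl-directed reduction with triacetoxyborohydride (Saksena–Evans type): the C1 hydroxyl exchanges onto boron and delivers hydride intramolecularly to the upper face of the C2 carbonyl, so the new hydroxyl lies on the lower face, trans to the C1 hydroxyl and to the epoxide oxygen. The reagent is too weak to reduce the ketone without this delivery and leaves the epoxide and alkenes alone.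

Step 13
Reactants: 16 (1R,2S,3R,4R,6S)-4-[(3S)-3-hydroxy-6-methylhepta-1,5-dien-2-yl]-1-methyl-7-oxabicyclo[4.1.0]heptane-2,3-diol; 17 angelic acid, (Z)-2-methylbut-2-enoic acid
Product: 19 (1S,2S,3R,4R,6S)-1-methyl-4-{(3S)-6-methyl-3-[(Z)-2-methylbut-2-enoyloxy]hepta-1,5-dien-2-yl}-7-oxabicyclo[4.1.0]heptane-2,3-diyl bis[(Z)-2-methylbut-2-enoate], via angeloyl 2,4,6-trichlorobenzoyl anhydride 18 (not isolated)
Conditions: 17, 2,4,6-trichlorobenzoyl chloride, Et3N, toluene, rt; filter off the ammonium chloride; then 16, Et3N, toluene, 75 °C
Reagents that add atoms: 2,4,6-trichlorobenzoyl chloride, O=C(Cl)c1c(Cl)cc(Cl)cc1Cl (its atoms stay in 18 only)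
Why: Yamaguchi-type esterification through the mixed anhydride 18, run without a nucleophilic catalyst because such catalysts add reversibly to the enoate and isomerise Z to E; the hindered aryl carbonyl of 18 directs the three hydroxyls to the angeloyl carbonyl. Acylation occurs at oxygen, so no stereocentre is touched; the ammonium chloride is removed first so that chloride cannot open the epoxide on heating, and the amine buffers the liberated aryl acid.

Step 14
Reactants: 19 (1S,2S,3R,4R,6S)-1-methyl-4-{(3S)-6-methyl-3-[(Z)-2-methylbut-2-enoyloxy]hepta-1,5-dien-2-yl}-7-oxabicyclo[4.1.0]heptane-2,3-diyl bis[(Z)-2-methylbut-2-enoate]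
Product: 20 (1S,2S,3R,4R,6S)-4-{(3S)-4-[(2R)-3,3-dimethyloxiran-2-yl]-3-[(Z)-2-methylbut-2-enoyloxy]but-1-en-2-yl}-1-methyl-7-oxabicyclo[4.1.0]heptane-2,3-diyl bis[(Z)-2-methylbut-2-enoate] (CNP0258231.1)
Conditions: 1,2:4,5-di-O-isopropylidene-β-D-erythro-2,3-hexodiulo-2,6-pyranose (D-fructose-derived Shi ketone, 30 mol %), Oxone (2KHSO5·KHSO4·K2SO4), K2CO3, n-Bu4NHSO4, MeCN/dimethoxymethane/aq. Na2B4O7 buffer (pH 10.5), 0 °C
Reagents that add atoms: potassium peroxymonosulfate (active component of Oxone), [K+].[O-]S(=O)(=O)OO
Why: Shi asymmetric epoxidation: the chiral dioxirane should react fastest with the unhindered, electron-rich trisubstituted C10=C11 alkene, while the C7 methylidene (flanked by two branched carbons and an allylic ester) and the three enoates are much slower. The spiro transition state of the D-fructose-derived ketone delivers oxygen to the face that gives 10R, independent of the remote C8 centre, and the mildly basic buffer preserves both epoxides.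

## Compound list

1 | methyl (2S)-oxirane-2-carboxylate | COC(=O)[C@@H]1CO1 | starting material
2 | (2-methylprop-1-en-1-yl)magnesium bromide | CC(C)=C[Mg]Br | starting material
3 | methyl (2S)-2-hydroxy-5-methylhex-4-enoate | COC(=O)[C@@H](O)CC=C(C)C | intermediate
4 | (2S)-2-hydroxy-N-methoxy-N,5-dimethylhex-4-enamide | CON(C)C(=O)[C@@H](O)CC=C(C)C | intermediate
5 | (4S)-4-hydroxy-7-methylocta-1,6-dien-3-one | C=CC(=O)[C@H](CC=C(C)C)O | intermediate
6 | 3-methylfuran | Cc1ccoc1 | starting material
7 | (2S)-2-hydroxy-5-methyl-1-[(1S,2S,4S)-5-methyl-7-oxabicyclo[2.2.1]hept-5-en-2-yl]hex-4-en-1-one (endo adduct) | O=C([C@H](CC=C(C)C)O)[C@H]1C[C@@H]2O[C@H]1C=C2C | intermediate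
8 | (2S)-5-methyl-1-[(1S,2S,4S)-5-methyl-7-oxabicyclo[2.2.1]hept-5-en-2-yl]-2-(triethylsilyloxy)hex-4-en-1-one | O=C([C@H](CC=C(C)C)O[Si](CC)(CC)CC)[C@H]1C[C@@H]2O[C@H]1C=C2C | intermediate
9 | exo C2 catecholboronate of 8, not isolated (1,3,2-benzodioxaborol-2-yl on C2 and the new hydrogen on C3, both on the face of the bridge oxygen) | O=C([C@H](CC=C(C)C)O[Si](CC)(CC)CC)[C@H]1C[C@@H]2O[C@H]1[C@@H](B3Oc4ccccc4O3)[C@@H]2C | intermediate
10 | (2S)-1-[(1R,2S,4S,5S,6S)-6-hydroxy-5-methyl-7-oxabicyclo[2.2.1]heptan-2-yl]-5-methyl-2-(triethylsilyloxy)hex-4-en-1-one | O=C([C@H](CC=C(C)C)O[Si](CC)(CC)CC)[C@H]1C[C@@H]2O[C@H]1[C@@H](O)[C@@H]2C | intermediate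
11 | (1R,2S,3S,4S,6R)-3-methyl-6-[(3S)-6-methyl-3-(triethylsilyloxy)hepta-1,5-dien-2-yl]-7-oxabicyclo[2.2.1]heptan-2-ol | C=C([C@H](CC=C(C)C)O[Si](CC)(CC)CC)[C@H]1C[C@@H]2O[C@H]1[C@@H](O)[C@@H]2C | intermediate
12 | (1R,3R,4S,6R)-3-methyl-6-[(3S)-6-methyl-3-(triethylsilyloxy)hepta-1,5-dien-2-yl]-7-oxabicyclo[2.2.1]heptan-2-one | C=C([C@H](CC=C(C)C)O[Si](CC)(CC)CC)[C@H]1C[C@@H]2O[C@H]1C(=O)[C@@H]2C | intermediate
13 | (5R,6R)-2-methyl-5-[(3S)-6-methyl-3-(triethylsilyloxy)hepta-1,5-dien-2-yl]-6-(triethylsilyloxy)cyclohex-2-en-1-one | C=C([C@H](CC=C(C)C)O[Si](CC)(CC)CC)[C@H]1CC=C(C)C(=O)[C@@H]1O[Si](CC)(CC)CC | intermediate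
14 | (1S,3R,4R,6S)-1-methyl-4-[(3S)-6-methyl-3-(triethylsilyloxy)hepta-1,5-dien-2-yl]-3-(triethylsilyloxy)-7-oxabicyclo[4.1.0]heptan-2-one | C=C([C@H](CC=C(C)C)O[Si](CC)(CC)CC)[C@H]1C[C@@H]2O[C@]2(C)C(=O)[C@@H]1O[Si](CC)(CC)CC | intermediate
15 | (1S,3R,4R,6S)-3-hydroxy-4-[(3S)-3-hydroxy-6-methylhepta-1,5-dien-2-yl]-1-methyl-7-oxabicyclo[4.1.0]heptan-2-one | C=C([C@H](CC=C(C)C)O)[C@H]1C[C@@H]2O[C@]2(C)C(=O)[C@@H]1O | intermediate
16 | (1R,2S,3R,4R,6S)-4-[(3S)-3-hydroxy-6-methylhepta-1,5-dien-2-yl]-1-methyl-7-oxabicyclo[4.1.0]heptane-2,3-diol | C=C([C@H](CC=C(C)C)O)[C@H]1C[C@@H]2O[C@]2(C)[C@@H](O)[C@@H]1O | intermediate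
17 | angelic acid, (Z)-2-methylbut-2-enoic acid | C/C=C(/C)C(=O)O | starting material
18 | (Z)-2-methylbut-2-enoic 2,4,6-trichlorobenzoic anhydride, not isolated | C/C=C(/C)C(=O)OC(=O)c1c(Cl)cc(Cl)cc1Cl | intermediate
19 | (1S,2S,3R,4R,6S)-1-methyl-4-{(3S)-6-methyl-3-[(Z)-2-methylbut-2-enoyloxy]hepta-1,5-dien-2-yl}-7-oxabicyclo[4.1.0]heptane-2,3-diyl bis[(Z)-2-methylbut-2-enoate] | C=C([C@H](CC=C(C)C)OC(=O)/C(C)=C\C)[C@H]1C[C@@H]2O[C@]2(C)[C@@H](OC(=O)/C(C)=C\C)[C@@H]1OC(=O)/C(C)=C\C | intermediate
20 | (1S,2S,3R,4R,6S)-4-{(3S)-4-[(2R)-3,3-dimethyloxiran-2-yl]-3-[(Z)-2-methylbut-2-enoyloxy]but-1-en-2-yl}-1-methyl-7-oxabicyclo[4.1.0]heptane-2,3-diyl bis[(Z)-2-methylbut-2-enoate] (CNP0258231.1) | C=C([C@H](C[C@H]1OC1(C)C)OC(=O)/C(C)=C\C)[C@H]1C[C@@H]2O[C@]2(C)[C@@H](OC(=O)/C(C)=C\C)[C@@H]1OC(=O)/C(C)=C\C | target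

## Step count and least certain steps

Total: 14 steps. Longest linear sequence: 14 steps, from 1 to 20; 2, 6 and 17 are bought.

**Step 4 (key step).** The most likely failure is conjugate alkylation at the furan α-carbon next to the methyl group, in which the zwitterion rearomatises by proton loss instead of closing the second bond. Next in likelihood are cycloreversion on warming and leakage to the exo or regioisomeric adduct, because a 3-alkylfuran is more nucleophilic, and its adduct more labile, than furan itself. Fallback: set out from 6 with the dienophile for which this catalysis is best established, 3-acryloyl-1,3-oxazolidin-2-one, and [Cu((S,S)-t-Bu-box)](SbF6)2 at −78 °C, to obtain the endo imide adduct F1. Aminolysis with MeONHMe·HCl/AlMe3 gives the Weinreb amide F2, and (4-methylpent-3-en-1-yl)magnesium bromide gives the homoprenyl ketone F3. Kinetic deprotonation at the C8 methylene (KN(SiMe3)2, THF, −78 °C) and Davis hydroxylation with the (camphorsulfonyl)oxaziridine enantiomer that gives 8S return to the route at 7. Face control then rests on the ligand alone, and C8 is set afterwards.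

**Step 6.** Competing reduction of the C7 carbonyl by the borane, slow turnover at a trisubstituted alkene and loss of material by cycloreversion while the alkene is still present are the risks. Fallback: set out from 8. Hydrosilylation with HSi(OEt)3 and Pt2[(CH2=CHSiMe2)2O]3 (Karstedt catalyst, zerovalent platinum), which does not reduce ketones and should add only to the strained alkene from the exo face, gives the exo C2 triethoxysilane F4. Tamao–Fleming oxidation (KF, KHCO3, H2O2, THF/MeOH) with retention returns to the route at 10.

**Step 10.** Base-induced epimerisation at C1 or loss of the C1 silyl ether may occur, and the facial preference of the peroxide addition may be eroded by the extra α'-substituent. Fallback: set out from 13 and reduce before oxidising. Luche reduction (NaBH4, CeCl3·7H2O, MeOH, −78 °C; axial attack) gives the lower-face allylic alcohol F5, and HF·pyridine gives the triene triol F6. Esterification with 18 as in step 13 gives the triene tris-angelate F7, and Shi epoxidation with a limited amount of Oxone gives the 10R chain epoxide F8. mCPBA/NaHCO3 in CH2Cl2 at 0 °C then epoxidises the ring alkene anti to the allylic C2 ester and returns to the route at 20. This replaces nucleophilic by electrophilic epoxidation, and the face selectivity of the last oxidation is the open point of the detour.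

**Step 12.** Facial selectivity may be poor if internal delivery is slow, because the C1–O bond must turn out of the carbonyl plane before hydride can be handed over; acid-promoted opening of the epoxide is a second risk. Fallback: set out from 14, before desilylation. NaBH4/CeCl3·7H2O in MeOH at −78 °C relies on approach control (axial attack from the upper face) to give the bis-silyl epoxy alcohol F9, and HF·pyridine then returns to the route at 16.

**Step 13.** Z to E isomerisation of the angeloyl units during prolonged heating, incomplete acylation of the hindered C2 hydroxyl and acyl migration between C1 and C2 are the risks. Fallback: set out from 16. Esterification with 2-[bis(2,2,2-trifluoroethoxy)phosphoryl]propanoic acid (DCC, DMAP, CH2Cl2; no alkene is present in the acyl group to isomerise) gives the tris(phosphonopropionate) F10. A threefold Still–Gennari olefination with acetaldehyde (KN(SiMe3)2, 18-crown-6, THF, −78 °C) builds the Z enoates in place and returns to the route at 19.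

## Further compounds

F1 | step 4 | 3-{[(1S,2S,4S)-5-methyl-7-oxabicyclo[2.2.1]hept-5-en-2-yl]carbonyl}-1,3-oxazolidin-2-one (endo imide adduct) | O=C(N1CCOC1=O)[C@H]1C[C@@H]2O[C@H]1C=C2C
F2 | step 4 | (1S,2S,4S)-N-methoxy-N,5-dimethyl-7-oxabicyclo[2.2.1]hept-5-ene-2-carboxamide (Weinreb amide) | CON(C)C(=O)[C@H]1C[C@@H]2O[C@H]1C=C2C
F3 | step 4 | 5-methyl-1-[(1S,2S,4S)-5-methyl-7-oxabicyclo[2.2.1]hept-5-en-2-yl]hex-4-en-1-one (homoprenyl ketone) | CC(C)=CCCC(=O)[C@H]1C[C@@H]2O[C@H]1C=C2C
F4 | step 6 | exo C2 triethoxysilane (10 with Si(OEt)3 in place of the C2 hydroxyl) | O=C([C@H](CC=C(C)C)O[Si](CC)(CC)CC)[C@H]1C[C@@H]2O[C@H]1[C@@H]([Si](OCC)(OCC)OCC)[C@@H]2C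
F5 | step 10 | (1R,5R,6R)-2-methyl-5-[(3S)-6-methyl-3-(triethylsilyloxy)hepta-1,5-dien-2-yl]-6-(triethylsilyloxy)cyclohex-2-en-1-ol (lower-face allylic alcohol) | C=C([C@H](CC=C(C)C)O[Si](CC)(CC)CC)[C@H]1CC=C(C)[C@@H](O)[C@@H]1O[Si](CC)(CC)CC
F6 | step 10 | (1R,2R,6R)-6-[(3S)-3-hydroxy-6-methylhepta-1,5-dien-2-yl]-3-methylcyclohex-3-ene-1,2-diol (triene triol) | C=C([C@H](CC=C(C)C)O)[C@H]1CC=C(C)[C@@H](O)[C@@H]1O
F7 | step 10 | tris[(Z)-2-methylbut-2-enoate] of F6 at the C1, C2 and C8 oxygens (triene tris-angelate) | C=C([C@H](CC=C(C)C)OC(=O)/C(C)=C\C)[C@H]1CC=C(C)[C@@H](OC(=O)/C(C)=C\C)[C@@H]1OC(=O)/C(C)=C\C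
F8 | step 10 | F7 with the (10R)-C10/C11 epoxide and the ring alkene intact | C=C([C@H](C[C@H]1OC1(C)C)OC(=O)/C(C)=C\C)[C@H]1CC=C(C)[C@@H](OC(=O)/C(C)=C\C)[C@@H]1OC(=O)/C(C)=C\C
F9 | step 12 | 14 with the C2 carbonyl reduced to the lower-face (2S) hydroxyl, both silyl ethers kept | C=C([C@H](CC=C(C)C)O[Si](CC)(CC)CC)[C@H]1C[C@@H]2O[C@]2(C)[C@@H](O)[C@@H]1O[Si](CC)(CC)CC
F10 | step 13 | tris{2-[bis(2,2,2-trifluoroethoxy)phosphoryl]propanoate} of 16 at the C1, C2 and C8 oxygens | C=C([C@H](CC=C(C)C)OC(=O)C(C)P(=O)(OCC(F)(F)F)OCC(F)(F)F)[C@H]1C[C@@H]2O[C@]2(C)[C@@H](OC(=O)C(C)P(=O)(OCC(F)(F)F)OCC(F)(F)F)[C@@H]1OC(=O)C(C)P(=O)(OCC(F)(F)F)OCC(F)(F)F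
A1 | alternative 1 | ethyl (1S,6R)-6-(benzyloxy)-4-methyl-5-oxocyclohex-3-ene-1-carboxylate | CCOC(=O)[C@H]1CC=C(C)C(=O)[C@@H]1OCc1ccccc1
A2 | alternative 1 | tert-butyl 4-(benzyloxy)-2-methyl-3-oxobutanoate | CC(C(=O)OC(C)(C)C)C(=O)COCc1ccccc1
A3 | alternative 1 | ethyl (E)-4-oxobut-2-enoate | CCOC(=O)/C=C/C=O
A4 | alternative 2 | 4-[2,2-dimethyl-5-(prop-1-en-2-yl)-1,3-dioxolan-4-yl]-9-methyl-5-methylidenedeca-1,8-dien-6-one (trans-dioxolane, configured as in the SMILES) | C=C(C)[C@H]1OC(C)(C)O[C@@H]1[C@H](CC=C)C(=C)C(=O)CC=C(C)C
A5 | alternative 2 | (E)-1-[2,2-dimethyl-5-(prop-1-en-2-yl)-1,3-dioxolan-4-yl]-6-methylhepta-1,5-dien-3-one (trans-dioxolane) | C=C(C)[C@H]1OC(C)(C)O[C@@H]1/C=C/C(=O)CC=C(C)C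
A6 | alternative 3 | 6-[(tert-butyldimethylsilyl)oxy]-5-{3-[(tert-butyldimethylsilyl)oxy]-6-methylhepta-1,5-dien-2-yl}-2-methylcyclohex-2-en-1-ol (configured as in the SMILES) | C=C([C@H](CC=C(C)C)O[Si](C)(C)C(C)(C)C)[C@H]1CC=C(C)[C@@H](O)[C@@H]1O[Si](C)(C)C(C)(C)C
A7 | alternative 3 | (Z)-2-[(tert-butyldimethylsilyl)oxy]-3-{3-[(tert-butyldimethylsilyl)oxy]-6-methylhepta-1,5-dien-2-yl}-6-iodohept-5-enal (configured as in the SMILES) | C=C([C@H](CC=C(C)C)O[Si](C)(C)C(C)(C)C)[C@@H](C/C=C(/C)I)[C@H](C=O)O[Si](C)(C)C(C)(C)C
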